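The cyclopentane ring (C1–C5, daucane numbering) is cut into a C2–C3–C4 homoenolate and the C1=C5 bond of a cycloheptenone. The feature exploited is hidden symmetry. With C6 as ketone and C9 as CH2, the seven-membered ring with its methyls on C1 and C8 is the mirror-symmetric 3,6-dimethylcyclohepta-2,6-dienone, and C4(OH)–C5–C6(=O) is an aldol retron. In the key step, ring-opened 1-isopropylcyclopropanol adds as a chiral copper/zinc homoenolate to one enantiotopic face of the two equivalent enone arms. The dienolate then closes onto the liberated isopropyl ketone, so both ring bonds and C1, C5 and C4 arise at once. The dienone comes from (4+3) dearomatization of 2,5-dimethylfuran.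

Key step: step 5

Numbering: daucane numbering is used throughout. C1 is the quaternary ring-fusion carbon (its CH3 is C15), C2 and C3 are the cyclopentane CH2 groups, C4 is the carbinol carbon bearing isopropyl, and C5 is the ring-fusion CH. C6 is the ester carbinol, C7=C8 is the alkene (CH3 on C8 is C14), C9 is the ketone and C10 is CH2. β is the face of C15.

Assumption: the sense of induction of the NHC ligand in step 5 cannot be predicted safely. The antipode that gives (8aS)-12 is taken; both antipodes are accessible.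

Step 1
Reactants: 1 2,5-dimethylfuran; 2 1,1,3,3-tetrabromopropan-2-one
Product: 4 (1R,5S)-1,5-dimethyl-8-oxabicyclo[3.2.1]oct-6-en-3-one (meso), via dibromo cycloadduct 3 (not isolated)
Conditions: Zn, B(OEt)3, THF, 0 °C to rt; then Zn–Cu, NH4Cl, MeOH, rt
Reagents that add atoms: none
Why: Zinc reduction of 2 gives the dibromo-oxyallyl cation, which adds across C2/C5 of the furan in a (4+3) cycloaddition (dearomatization) and is then reductively debrominated; the product is meso, so no stereochemical issue arises.

Step 2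
Reactants: 4 (1R,5S)-1,5-dimethyl-8-oxabicyclo[3.2.1]oct-6-en-3-one
Product: 5 (1R,5S)-1,5-dimethyl-8-oxabicyclo[3.2.1]octan-3-one (meso)
Conditions: H2 (1 atm), 10% Pd/C, EtOAc, rt
Reagents that add atoms: none
Why: Catalytic hydrogenation saturates the strained disubstituted alkene and leaves the ketone and the ether bridge untouched.

Step 3
Reactants: 5 (1R,5S)-1,5-dimethyl-8-oxabicyclo[3.2.1]octan-3-one
Product: 7 3,6-dimethylcyclohepta-2,6-dien-1-one, via hydroxy enone 6 (not isolated)
Conditions: p-TsOH·H2O (10 mol %), toluene, reflux, Dean–Stark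
Reagents that add atoms: none
Why: Both tertiary bridgehead C–O bonds are β to the ketone, so acid-catalysed β-elimination through the enol opens the bridge to 6 and dehydration of its tertiary β-hydroxy ketone gives the doubly conjugated dienone (the known acid cleavage of hydrogenated furan–oxyallyl adducts to cycloheptadienones).

Step 4
Reactants: 8 methyl 2-methylpropanoate
Product: 9 1-(propan-2-yl)cyclopropan-1-ol
Conditions: EtMgBr (2.4 equiv), Ti(OiPr)4 (15 mol %), Et2O, 0 °C to rt; dilute H2SO4 work-up
Reagents that add atoms: ethylmagnesium bromide, CC[Mg]Br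
Why: Kulinkovich cyclopropanation, in which the titanacyclopropane formed from EtMgBr acts as a 1,2-dicarbanion on the ester carbonyl.

Step 5
Reactants: 7 3,6-dimethylcyclohepta-2,6-dien-1-one; 9 1-(propan-2-yl)cyclopropan-1-ol
Product: 12 (3R,3aR,8aS)-3-hydroxy-6,8a-dimethyl-3-(propan-2-yl)-2,3,3a,7,8,8a-hexahydroazulen-4(1H)-one, via zinc homoenolate 10 (not isolated), via zinc dienolate 11 (not isolated)
Conditions: 9 (2.2 equiv), Et2Zn (1.1 equiv), THF, 0 to 40 °C; then 7, (CuOTf)2·C6H6 (2.5 mol %), chiral sulfonate-bearing NHC–Ag complex (2.5 mol %), −15 °C to rt, aged at rt; aq NH4Cl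
Reagents that add atoms: none
Why: Proposed new method: zinc alkoxide formation and strain-driven β-carbon elimination turn 9 into the homoenolate 10, whose CH2 (C2) is handed to the chiral NHC–copper centre and added 1,4 to C1 of 7, and the zinc dienolate 11 then attacks its own isopropyl ketone through C5 to make the C4–C5 bond. The closest known reaction types are the conjugate addition/aldol (3+2) annulation of zinc homoenolates generated from cyclopropanols with acyclic enones, and the NHC–copper-catalysed enantioselective addition of dialkylzincs to β-methylcycloalkenones, which builds such quaternary centres also in seven-membered rings; their merger on a cyclic β,β-disubstituted acceptor has not been shown. The only ring closed, the cyclopentane, forms by a 5-(enolexo)-exo-trig aldol addition. C1 is set by the ligand, which only has to tell apart the enantiotopic faces because the two enone arms are equivalent by symmetry; C4 is set relative to C5 by the six-membered zinc chelate of the two oxygens, which holds O4 syn to C6 and turns the isopropyl group towards H5; the trans junction at C5 relies on reversibility of the tertiary zinc aldolate, so that ageing at room temperature should drain a first-formed cis junction into the isomer with both new ring bonds equatorial on the cycloheptenone chair. The step needs transfer of the homoenolate alone and a single addition: both ethyl groups of Et2Zn have left as ethane before catalyst and 7 are added, and the surviving C7=C8 enone arm, now next to the congested chelated aldolate, should react more slowly than 7. Aprotic, weakly basic zinc conditions are chosen to keep the aldolate from losing water.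

Step 6
Reactants: 12 (3R,3aR,8aS)-3-hydroxy-6,8a-dimethyl-3-(propan-2-yl)-2,3,3a,7,8,8a-hexahydroazulen-4(1H)-one
Product: 13 (3R,3aS,4S,8aS)-6,8a-dimethyl-3-(propan-2-yl)-1,2,3,3a,4,7,8,8a-octahydroazulene-3,4-diol
Conditions: Me4NBH(OAc)3, MeCN–AcOH 1:1, −30 °C
Reagents that add atoms: none
Why: Evans–Saksena reduction, in which the β-oriented C4 hydroxyl exchanges an acetate on boron and delivers hydride intramolecularly in 1,2 fashion to the β face of the C6 ketone, which sets the 6α (S) carbinol anti to O4.

Step 7
Reactants: 13 (3R,3aS,4S,8aS)-6,8a-dimethyl-3-(propan-2-yl)-1,2,3,3a,4,7,8,8a-octahydroazulene-3,4-diol; 14 4-acetoxybenzoic acid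
Product: 15 (3R,3aS,4S,8aS)-3-hydroxy-6,8a-dimethyl-3-(propan-2-yl)-1,2,3,3a,4,7,8,8a-octahydroazulen-4-yl 4-acetoxybenzoate
Conditions: DCC, DMAP (cat.), CH2Cl2, rt
Reagents that add atoms: none
Why: Steglich esterification acylates the secondary allylic 6-OH while the tertiary 4-OH stays inert, and no stereocentre is touched.

Step 8
Reactants: 15 (3R,3aS,4S,8aS)-3-hydroxy-6,8a-dimethyl-3-(propan-2-yl)-1,2,3,3a,4,7,8,8a-octahydroazulen-4-yl 4-acetoxybenzoate
Product: 17 (3R,3aS,4S,8aR)-3-hydroxy-6,8a-dimethyl-7-oxo-3-(propan-2-yl)-1,2,3,3a,4,7,8,8a-octahydroazulen-4-yl 4-acetoxybenzoate, via allylic alcohol 16 (not isolated)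
Conditions: SeO2 (30 mol %), TBHP, CH2Cl2, rt; then DMP, CH2Cl2, 0 °C
Reagents that add atoms: tert-butyl hydroperoxide, CC(C)(C)OO (terminal oxygen source, relayed through SeO2)
Why: Riley allylic oxidation (ene reaction, then [2,3]-shift) attacks the ring CH2 on the more substituted alkene terminus C8, that is C9, and leaves C7=C8 in place, and Dess–Martin oxidation converges the C9 alcohol epimers on the enone.

Step 9
Reactants: 17 (3R,3aS,4S,8aR)-3-hydroxy-6,8a-dimethyl-7-oxo-3-(propan-2-yl)-1,2,3,3a,4,7,8,8a-octahydroazulen-4-yl 4-acetoxybenzoate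
Product: 18 lancerodiol p-hydroxybenzoate, (3R,3aS,4S,8aR)-3-hydroxy-6,8a-dimethyl-7-oxo-3-(propan-2-yl)-1,2,3,3a,4,7,8,8a-octahydroazulen-4-yl 4-hydroxybenzoate
Conditions: NH4OAc, MeOH–H2O 4:1, rt
Reagents that add atoms: none
Why: The aryl acetate is a far better acyl donor than the hindered alkyl benzoate, so neutral ammonium-acetate-promoted solvolysis should free the phenol without touching the C6 ester, the γ-acyloxy enone or any stereocentre.

Compound list
1 | 2,5-dimethylfuran | Cc1ccc(C)o1 | starting material
2 | 1,1,3,3-tetrabromopropan-2-one | O=C(C(Br)Br)C(Br)Br | starting material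
3 | 2,4-dibromo-1,5-dimethyl-8-oxabicyclo[3.2.1]oct-6-en-3-one (bromide epimers) | C[C@@]12C=C[C@@](C)(O1)C(Br)C(=O)C2Br | intermediate
4 | (1R,5S)-1,5-dimethyl-8-oxabicyclo[3.2.1]oct-6-en-3-one (meso) | C[C@@]12C=C[C@@](C)(O1)CC(=O)C2 | intermediate
5 | (1R,5S)-1,5-dimethyl-8-oxabicyclo[3.2.1]octan-3-one (meso) | C[C@@]12CC[C@@](C)(O1)CC(=O)C2 | intermediate
6 | 6-hydroxy-3,6-dimethylcyclohept-2-en-1-one (racemic) | CC1=CC(=O)CC(C)(O)CC1 | intermediate
7 | 3,6-dimethylcyclohepta-2,6-dien-1-one | CC1=CC(=O)C=C(C)CC1 | intermediate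
8 | methyl 2-methylpropanoate | COC(=O)C(C)C | starting material
9 | 1-(propan-2-yl)cyclopropan-1-ol | CC(C)C1(O)CC1 | intermediate
10 | bis(4-methyl-3-oxopentyl)zinc (zinc homoenolate) | CC(C)C(=O)CC[Zn]CCC(=O)C(C)C | intermediate
11 | (4-methyl-3-oxopentyl)zinc (7S)-4,7-dimethyl-7-(4-methyl-3-oxopentyl)cyclohepta-1,3-dien-2-olate (zinc dienolate) | CC1=CC(O[Zn]CCC(=O)C(C)C)=C[C@](C)(CCC(=O)C(C)C)CC1 | intermediate
12 | (3R,3aR,8aS)-3-hydroxy-6,8a-dimethyl-3-(propan-2-yl)-2,3,3a,7,8,8a-hexahydroazulen-4(1H)-one (trans-fused; 15-CH3 β, 4-OH β, H5 α) | CC1=CC(=O)[C@@H]2[C@](C)(CC[C@@]2(O)C(C)C)CC1 | intermediate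
13 | (3R,3aS,4S,8aS)-6,8a-dimethyl-3-(propan-2-yl)-1,2,3,3a,4,7,8,8a-octahydroazulene-3,4-diol (6α-OH) | CC1=C[C@H](O)[C@@H]2[C@](C)(CC[C@@]2(O)C(C)C)CC1 | intermediate
14 | 4-acetoxybenzoic acid | CC(=O)Oc1ccc(cc1)C(O)=O | starting material
15 | (3R,3aS,4S,8aS)-3-hydroxy-6,8a-dimethyl-3-(propan-2-yl)-1,2,3,3a,4,7,8,8a-octahydroazulen-4-yl 4-acetoxybenzoate | CC1=C[C@H](OC(=O)c2ccc(OC(C)=O)cc2)[C@@H]2[C@](C)(CC[C@@]2(O)C(C)C)CC1 | intermediate
16 | 15 carrying a hydroxyl group on C9 (azulene C7), both C9 epimers | CC1=C[C@H](OC(=O)c2ccc(OC(C)=O)cc2)[C@@H]2[C@](C)(CC[C@@]2(O)C(C)C)CC1O | intermediate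
17 | (3R,3aS,4S,8aR)-3-hydroxy-6,8a-dimethyl-7-oxo-3-(propan-2-yl)-1,2,3,3a,4,7,8,8a-octahydroazulen-4-yl 4-acetoxybenzoate | CC1=C[C@H](OC(=O)c2ccc(OC(C)=O)cc2)[C@@H]2[C@](C)(CC[C@@]2(O)C(C)C)CC1=O | intermediate
18 | lancerodiol p-hydroxybenzoate | CC1=C[C@H](OC(=O)c2ccc(O)cc2)[C@@H]2[C@](C)(CC[C@@]2(O)C(C)C)CC1=O | target

Total step count: 9. Longest linear sequence: 8 (steps 1, 2, 3, 5, 6, 7, 8, 9).

Steps most likely to fail

Step 5. Three things may go wrong:
- The carbonyl-chelated homoenolate may transfer too slowly to the β,β-disubstituted acceptor.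
- The aldol may close kinetically to the cis ring junction and not equilibrate.
- The aldolate may lose water.

The fallback runs from 7 back to 12 by known reaction types only. Commercial isopropyl vinyl ketone is converted with TMSBr and ethylene glycol into the bromo ketal F1, and this with magnesium into the Grignard reagent F2. Copper/chiral-NHC-catalysed conjugate addition of F2 to 7, established for alkyl Grignard reagents and β-methylcycloalkenones, gives the ketal enone F3. Aqueous HCl frees the diketone F4, which KOH in MeOH condenses to the cross-conjugated dienone F5. Only C1 is stereogenic in F5, so the ring-junction question is postponed. CBS reduction (the antipode that delivers hydride to the α face) gives the 6β-allylic alcohol F6. Hydroxyl-directed epoxidation (VO(acac)2, TBHP) gives the syn β-epoxy alcohol F7, and Dess–Martin oxidation gives the epoxy ketone F8. SmI2 in THF–MeOH at −78 °C then cleaves the C5–O bond to 12. The epoxide fixes O4 on the β face. C5 is protonated, or equilibrated with Et3N, to the trans junction, because its epimer would place C6 cis to the isopropyl group.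

Step 8. Oxidation of the C14 methyl group may compete, or the alkene may be transposed during oxygen transfer. The fallback runs from 12 back to 17. The oxidation is moved to the enone stage, where C9 is the only γ-methylene. Pd(OH)2/C–TBHP γ-oxidation of the enone gives the ene-dione F9. The Evans–Saksena reduction then touches only the C6 ketone, which has the β-hydroxyl group, and gives lancerodiol F10. Steglich esterification with 14 gives 17.

Step 6. The hindered tertiary alcohol may fail to bind boron, so that hydride arrives intermolecularly from the α face. The fallback runs from 12 back to 15. Luche reduction uses exactly that external attack, opposite the angular methyl group, to give the 6β-alcohol F11. Mitsunobu esterification with 14 (PPh3, DIAD) inverts C6 and installs the ester in one operation, giving 15.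

Further compounds
F1 | step 5 | 2-(2-bromoethyl)-2-(propan-2-yl)-1,3-dioxolane | CC(C)C1(CCBr)OCCO1
F2 | step 5 | {2-[2-(propan-2-yl)-1,3-dioxolan-2-yl]ethyl}magnesium bromide | CC(C)C1(CC[Mg]Br)OCCO1
F3 | step 5 | (6S)-3,6-dimethyl-6-{2-[2-(propan-2-yl)-1,3-dioxolan-2-yl]ethyl}cyclohept-2-en-1-one | CC1=CC(=O)C[C@](C)(CCC2(C(C)C)OCCO2)CC1
F4 | step 5 | (6S)-3,6-dimethyl-6-(4-methyl-3-oxopentyl)cyclohept-2-en-1-one | CC1=CC(=O)C[C@](C)(CCC(=O)C(C)C)CC1
F5 | step 5 | (8aS)-6,8a-dimethyl-3-(propan-2-yl)-2,7,8,8a-tetrahydroazulen-4(1H)-one | CC1=CC(=O)C2=C(C(C)C)CC[C@]2(C)CC1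
F6 | step 5 | (4R,8aS)-6,8a-dimethyl-3-(propan-2-yl)-1,2,4,7,8,8a-hexahydroazulen-4-ol (6β-OH) | CC1=C[C@@H](O)C2=C(C(C)C)CC[C@]2(C)CC1
F7 | step 5 | 4β,5β-epoxide of F6 (epoxide syn to the 6β-OH) | CC1=C[C@@H](O)[C@]23O[C@@]2(C(C)C)CC[C@]3(C)CC1
F8 | step 5 | 4β,5β-epoxy-6-ketone derived from F7 | CC1=CC(=O)[C@]23O[C@@]2(C(C)C)CC[C@]3(C)CC1
F9 | step 8 | 9-oxo derivative of 12 (C6,C9 ene-dione) | CC1=CC(=O)[C@@H]2[C@](C)(CC[C@@]2(O)C(C)C)CC1=O
F10 | step 8 | lancerodiol (4β,6α-dihydroxydauc-7-en-9-one) | CC1=C[C@H](O)[C@@H]2[C@](C)(CC[C@@]2(O)C(C)C)CC1=O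
F11 | step 6 | 6-epimer of 13 (6β-OH) | CC1=C[C@@H](O)[C@@H]2[C@](C)(CC[C@@]2(O)C(C)C)CC1
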